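Everything rests on cutting both bonds to C8. In the cross-conjugated dienone C14=C7–C8(=O)–C9=C10 this carbonyl carbon lies between two sp2 carbons and can be delivered as CO. A single carbonylative Stille coupling should therefore forge C7–C8 and C8–C9 together, giving the α-methylene ketone and the E-enone without enolate chemistry on the product. The electrophile is the C7 enol triflate of a carvone-derived cyclohexane ring fused to the C3–C4 oxirane, already carrying the C5 ketone and the C6 isovalerate; C7 and C14 stem from the acetyl group that ozonolysis of carvone's isopropenyl unit leaves. The nucleophile is an E-alkenylstannane whose C11 hydroperoxide is masked as a peroxyketal, so one mild hydrolysis ends the route.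

Key step: step 12

Remarks on the chemistry
- Numbering is that of the target throughout. Ring: C1 carries the side chain, C2 is the CH2, C3–C4 is the oxirane (methyl on C4), C5 is the ring ketone, C6 carries the ester. Side chain: C7 with its methylene C14, C8 (carbonyl), C9=C10, C11 (peroxy carbon).
- The target has the C6 ester trans to the C1 side chain and the oxirane cis to it. (R)-Carvone already has the required arrangement at C1; only the descriptor changes, to S, because the priorities change.
- The C5 silyl ether is removed and C5 is oxidised before the coupling. The peroxide-bearing dienone then meets only dilute acetic acid, never fluoride, base or an oxidant.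
- Peroxides 13–17 are kept in solution behind a shield and are never distilled.

Step 1
Reactants: 1 (R)-carvone; 2 3-methylbutanoic acid
Product: 3 trans-6-(3-methylbutanoyloxy)carvone (ester on C6, on the ring face opposite the C1 isopropenyl group)
Conditions: Mn(OAc)3·2H2O (2.5 equiv), 2 (10 equiv), benzene, reflux, Dean–Stark
Reagents that add atoms: none
Why: Mn(OAc)3 α'-acyloxylation of an enone: after carboxylate exchange on trivalent manganese the metal enolate forms on the α'-side (C6) and the isovalerate is transferred to the face of C6 away from the neighbouring isopropenyl group, so the trans (diequatorial, also the more stable) isomer should predominate, the minor cis isomer being removed by chromatography.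

Step 2
Reactants: 3 trans-6-(3-methylbutanoyloxy)carvone
Product: 4 C5 allylic alcohol (C5–OH cis to the C1 isopropenyl group, trans to the C6 ester)
Conditions: NaBH4, CeCl3·7H2O, MeOH, −78 °C; cold aq. NH4Cl quench
Reagents that add atoms: none
Why: Luche reduction: cerium-activated borohydride adds 1,2 and axially to the half-chair in which the C1 and C6 substituents are equatorial, which should set C5 with an equatorial hydroxyl, cis to the isopropenyl group and trans to the ester, and the cold near-neutral quench keeps the isovalerate from migrating to the new hydroxyl.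

Step 3
Reactants: 4 C5 allylic alcohol
Product: 5 3,4-epoxy alcohol (oxirane on the face of the C5 hydroxyl, hence cis to the C1 isopropenyl group and trans to the C6 ester)
Conditions: VO(acac)2 (5 mol %), t-BuOOH (in decane), CH2Cl2, 0 °C to rt
Reagents that add atoms: tert-butyl hydroperoxide, CC(C)(C)OO
Why: Hydroxyl-directed vanadium-catalysed epoxidation: the C5 alkoxide bound to vanadium delivers the peroxide oxygen to its own face of the C3=C4 alkene, setting C3 and C4 together, while the remote, undirected isopropenyl alkene is left alone.

Step 4
Reactants: 5 3,4-epoxy alcohol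
Product: 6 C5 triethylsilyl ether of 5
Conditions: Et3SiCl, imidazole, DMF, 0 °C to rt
Reagents that add atoms: chlorotriethylsilane, CC[Si](Cl)(CC)CC
Why: Standard silyl ether formation with a silyl chloride and imidazole; no stereocentre changes, and the weakly basic medium avoids acyl migration and Payne rearrangement.

Step 5
Reactants: 6 C5 triethylsilyl ether
Product: 8 C1 acetyl compound (methyl ketone; C7 is the carbonyl carbon, its methyl is the future C14), via ozonide 7 (not isolated)
Conditions: O3, CH2Cl2, −78 °C; then PPh3, −78 °C to rt
Reagents that add atoms: ozone, [O-][O+]=O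
Why: Ozonolysis with reductive work-up cleaves the only C=C bond, the 1,1-disubstituted isopropenyl alkene, through the 1,2,4-trioxolane to the methyl ketone under neutral conditions that leave C1, the oxirane, the ester and the silyl ether untouched.

Step 6
Reactants: 8 C1 acetyl compound
Product: 9 C7 enol triflate (C14 methylene) with C5–O-triethylsilyl and C6–O-(3-methylbutanoyl)
Conditions: KN(SiMe3)2 (1.05 equiv) added to 8 and N-(5-chloropyridin-2-yl)triflimide in THF, −78 °C
Reagents that add atoms: N-(5-chloropyridin-2-yl)-1,1,1-trifluoro-N-(trifluoromethanesulfonyl)methanesulfonamide (Comins' reagent), O=S(=O)(N(c1ccc(Cl)cn1)S(=O)(=O)C(F)(F)F)C(F)(F)F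
Why: Kinetic enolisation and O-triflation with trapping in the flask: the hindered amide base takes a proton from the methyl group, not the tertiary C1–H, and the potassium enolate is sulfonylated at −78 °C as it forms, before it can attack the neighbouring ester, so C1 is not touched.

Step 7
Reactants: 9 C7 enol triflate with C5–O-triethylsilyl
Product: 10 C7 enol triflate with free C5 hydroxyl
Conditions: AcOH/THF/H2O (3:1:1), rt
Reagents that add atoms: none
Why: Acid-catalysed solvolysis of the triethylsilyl ether; dilute acetic acid spares the enol triflate, the oxirane and the ester, and the absence of base or fluoride avoids migration of the isovalerate to the freed C5 hydroxyl.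

Step 8
Reactants: 10 C7 enol triflate with free C5 hydroxyl
Product: 11 C7 enol triflate of the 3,4-epoxy C5 ketone bearing the C6 isovalerate (coupling precursor)
Conditions: Dess–Martin periodinane, CH2Cl2, 0 °C to rt
Reagents that add atoms: none
Why: Dess–Martin oxidation of the secondary alcohol gives the α,β-epoxy ketone under non-basic conditions that should neither epimerise the α-acyloxy centre C6 nor affect the enol triflate.

Step 9
Reactants: 12 2-methylbut-3-yn-2-ol
Product: 13 2-hydroperoxy-2-methylbut-3-yne
Conditions: 50% aq. H2O2 (excess), H2SO4, 0–5 °C; extracted, kept in solution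
Reagents that add atoms: hydrogen peroxide, OO
Why: Acid-catalysed SN1 perhydrolysis of a tertiary alcohol: the tertiary propargylic cation is captured by hydrogen peroxide, the usual route to tertiary hydroperoxides, and no stereocentre is involved.

Step 10
Reactants: 13 2-hydroperoxy-2-methylbut-3-yne
Product: 14 2-[(2-methoxypropan-2-yl)peroxy]-2-methylbut-3-yne
Conditions: 2-methoxypropene, PPTS (cat.), CH2Cl2, 0 °C
Reagents that add atoms: 2-methoxypropene, C=C(C)OC
Why: Acid-catalysed Markovnikov addition of the hydroperoxide O–H to the enol ether gives the peroxyketal, which removes the acidic, easily reduced O–H yet stays cleavable by mild aqueous acid.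

Step 11
Reactants: 14 2-[(2-methoxypropan-2-yl)peroxy]-2-methylbut-3-yne
Product: 15 (E)-tributyl{3-[(2-methoxypropan-2-yl)peroxy]-3-methylbut-1-en-1-yl}stannane
Conditions: Bu3SnH (1.1 equiv, slow addition), PdCl2(PPh3)2 (2 mol %), THF, 0 °C to rt, dark
Reagents that add atoms: tributyltin hydride, CCCC[SnH](CCCC)CCCC
Why: Palladium-catalysed syn-hydrostannation of a terminal alkyne: hydrogen and tin add to the same face with tin on the terminal carbon, away from the quaternary C11, which should give the E-alkenylstannane, and the dialkyl peroxyketal should not be reduced by the tin hydride without radical initiation.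

Step 12
Reactants: 11 C7 enol triflate of the epoxy ketone; 15 (E)-alkenylstannane
Product: 16 peroxyketal of the target (full carbon skeleton, C11–OO–C(CH3)2OCH3)
Conditions: Pd2(dba)3 (5 mol %), AsPh3 (40 mol %), LiCl (3 equiv), CO (3 bar), NMP, 40 °C; 15 added slowly
Reagents that add atoms: carbon monoxide, [C-]#[O+]
Why: Zerovalent palladium inserts into the C7–OTf bond of 11, CO inserts into the alkenyl–palladium bond (forming C7–C8) to give a divalent acylpalladium, the E-alkenyl group of 15 is transferred from tin, and reductive elimination forms C8–C9 and returns zerovalent palladium. The closest known reaction type is the carbonylative Stille coupling of enol triflates with alkenylstannanes to divinyl ketones. No ring is closed and no stereocentre is made; the E geometry of C9=C10 comes unchanged from 15, and the neutral, base-free medium leaves C1 and the enolisable C6 as they are. The step needs CO insertion to precede transmetalation, which CO pressure and slow addition of 15 should secure, helped by the α-branched alkenylpalladium being slow to couple directly. It also needs palladium to react only at the triflate, the one alkenyl C–O bond in 11, the oxirane and the ester being neither allylic nor vinylic. The peroxyketal has no O–H and is a poor oxidant for soft zerovalent palladium, and AsPh3, unlike a triarylphosphine, should not take oxygen from it.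

Step 13
Reactants: 16 peroxyketal of the target
Product: 17 CNP0241468.1, (1S,3S,4S,6S)-4-[(4E)-5-hydroperoxy-5-methyl-3-oxohexa-1,4-dien-2-yl]-1-methyl-2-oxo-7-oxabicyclo[4.1.0]heptan-3-yl 3-methylbutanoate
Conditions: AcOH/THF/H2O (4:2:1), rt
Reagents that add atoms: none
Why: Acid-catalysed hydrolysis of the acyclic peroxyketal releases the C11 hydroperoxide with loss of acetone and methanol; aqueous acetic acid at room temperature should be too weak to open the keto-deactivated oxirane, cleave the ester or add to the dienone, and no stereocentre is touched.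

Compound list
1 | (R)-carvone | C=C(C)[C@@H]1CC=C(C)C(=O)C1 | starting material
2 | 3-methylbutanoic acid | CC(C)CC(=O)O | starting material
3 | trans-6-(3-methylbutanoyloxy)carvone | C=C(C)[C@@H]1CC=C(C)C(=O)[C@H]1OC(=O)CC(C)C | intermediate
4 | C5 allylic alcohol (OH cis to isopropenyl, trans to ester) | C=C(C)[C@@H]1CC=C(C)[C@H](O)[C@H]1OC(=O)CC(C)C | intermediate
5 | 3,4-epoxy alcohol (oxirane cis to C5–OH) | C=C(C)[C@@H]1C[C@@H]2O[C@]2(C)[C@H](O)[C@H]1OC(=O)CC(C)C | intermediate
6 | C5 triethylsilyl ether of 5 | C=C(C)[C@@H]1C[C@@H]2O[C@]2(C)[C@H](O[Si](CC)(CC)CC)[C@H]1OC(=O)CC(C)C | intermediate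
7 | ozonide of 6 (1,2,4-trioxolane at C7, mixture of C7 epimers) | CC3(OCOO3)[C@@H]1C[C@@H]2O[C@]2(C)[C@H](O[Si](CC)(CC)CC)[C@H]1OC(=O)CC(C)C | intermediate (not isolated)
8 | C1 acetyl compound (methyl ketone) | CC(=O)[C@@H]1C[C@@H]2O[C@]2(C)[C@H](O[Si](CC)(CC)CC)[C@H]1OC(=O)CC(C)C | intermediate
9 | C7 enol triflate, C5–O-triethylsilyl | C=C(OS(=O)(=O)C(F)(F)F)[C@@H]1C[C@@H]2O[C@]2(C)[C@H](O[Si](CC)(CC)CC)[C@H]1OC(=O)CC(C)C | intermediate
10 | C7 enol triflate, C5–OH | C=C(OS(=O)(=O)C(F)(F)F)[C@@H]1C[C@@H]2O[C@]2(C)[C@H](O)[C@H]1OC(=O)CC(C)C | intermediate
11 | C7 enol triflate, C5 ketone (coupling precursor) | C=C(OS(=O)(=O)C(F)(F)F)[C@@H]1C[C@@H]2O[C@]2(C)C(=O)[C@H]1OC(=O)CC(C)C | intermediate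
12 | 2-methylbut-3-yn-2-ol | C#CC(C)(C)O | starting material
13 | 2-hydroperoxy-2-methylbut-3-yne | C#CC(C)(C)OO | intermediate
14 | 2-[(2-methoxypropan-2-yl)peroxy]-2-methylbut-3-yne | C#CC(C)(C)OOC(C)(C)OC | intermediate
15 | (E)-tributyl{3-[(2-methoxypropan-2-yl)peroxy]-3-methylbut-1-en-1-yl}stannane | CCCC[Sn](CCCC)(CCCC)/C=C/C(C)(C)OOC(C)(C)OC | intermediate
16 | peroxyketal of the target | C=C(C(=O)/C=C/C(C)(C)OOC(C)(C)OC)[C@@H]1C[C@@H]2O[C@]2(C)C(=O)[C@H]1OC(=O)CC(C)C | intermediate
17 | CNP0241468.1 | C=C(C(=O)/C=C/C(C)(C)OO)[C@@H]1C[C@@H]2O[C@]2(C)C(=O)[C@H]1OC(=O)CC(C)C | target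

Total step count: 13. Longest linear sequence: 10 steps (steps 1–8, 12, 13); the stannane branch (steps 9–11) joins at step 12.

Steps most likely to fail

1. Step 12. The peroxyketal may be reduced or ionised at its allylic C–O bond by palladium or tin, or transmetalation may outrun CO insertion so that the two alkenyl groups join without C8. The fallback keeps the peroxide out of the palladium step; it sets out from 11 and comes back at 17. Carbonylative Stille coupling of 11 with commercial tributyl(3-methylbut-2-en-1-yl)stannane under the step 12 conditions should give the β,γ-unsaturated prenyl ketone F1. A Schenck ene reaction of F1 with singlet oxygen (O2, tetraphenylporphyrin, visible light, CH2Cl2, 0 °C) should then take a hydrogen from C9, move the alkene to C9=C10 (E) and place the hydroperoxide on C11, giving 17 directly. The electron-poor C7=C14 alkene is inert to singlet oxygen; the regioisomeric C10 hydroperoxide that the ene reaction can also form would be removed by chromatography.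

2. Step 6. The enolate may take over the neighbouring isovaleryl group (intramolecular Claisen-type acyl shift), or enolisation toward C1 may expel the C6 carboxylate. The fallback installs the ester only after the triflate; it sets out from 1 and comes back at 11.
- Luche reduction of 1 gives cis-carveol F2, and VO(acac)2/t-BuOOH gives the syn epoxy alcohol F3.
- Et3SiCl/imidazole gives the silyl ether F4.
- Ozone gives the ozonide F5 (not isolated) and PPh3 the methyl ketone F6, which has no oxygen on C6.
- Triflation as in step 6 gives the enol triflate F7.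
- AcOH/THF/H2O gives the alcohol F8, and Dess–Martin periodinane the epoxy ketone F9.
- LiN(SiMe3)2 (THF, −78 °C; C6 is the only enolisable position) gives the lithium enolate F10 (not isolated). 2-(Phenylsulfonyl)-3-phenyloxaziridine hydroxylates it on the face away from the C1 substituent to the α'-hydroxy ketone F11.
- Steglich esterification of F11 with 2 (EDC·HCl, DMAP, CH2Cl2) gives 11.

3. Step 1. Facial selectivity at C6 may be poor, and acetate may be transferred in place of isovalerate. The fallback is Rubottom oxidation followed by esterification; it sets out from 1 and comes back at 3. LiN(iPr)2 and Me3SiCl (THF, −78 °C) convert 1 into the cross-conjugated trimethylsilyl dienol ether F12. mCPBA (NaHCO3, CH2Cl2, −20 °C) oxidises its electron-rich enol ether alkene from the face away from the isopropenyl group, and silyl migration gives the 6-(trimethylsilyloxy) ketone F13 (not isolated). Aqueous citric acid hydrolyses it to trans-6-hydroxycarvone F14. Steglich esterification of F14 with 2 (EDC·HCl, DMAP, CH2Cl2) gives 3.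

Further compounds
F1 | step 12 | prenyl ketone (C8 ketone with C9H2–C10H=C11(CH3)2), ring as in 11 | C=C(C(=O)CC=C(C)C)[C@@H]1C[C@@H]2O[C@]2(C)C(=O)[C@H]1OC(=O)CC(C)C
F2 | step 6 | cis-carveol, (1R,5R) | C=C(C)[C@@H]1CC=C(C)[C@H](O)C1
F3 | step 6 | cis-carveol 3,4-epoxide (oxirane cis to C5–OH) | C=C(C)[C@@H]1C[C@@H]2O[C@]2(C)[C@H](O)C1
F4 | step 6 | C5 triethylsilyl ether of F3 | C=C(C)[C@@H]1C[C@@H]2O[C@]2(C)[C@H](O[Si](CC)(CC)CC)C1
F5 | step 6 | ozonide of F4 (1,2,4-trioxolane at C7) | CC3(OCOO3)[C@@H]1C[C@@H]2O[C@]2(C)[C@H](O[Si](CC)(CC)CC)C1
F6 | step 6 | C1 acetyl compound without C6 oxygen | CC(=O)[C@@H]1C[C@@H]2O[C@]2(C)[C@H](O[Si](CC)(CC)CC)C1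
F7 | step 6 | C7 enol triflate, C5–O-triethylsilyl, C6 unsubstituted | C=C(OS(=O)(=O)C(F)(F)F)[C@@H]1C[C@@H]2O[C@]2(C)[C@H](O[Si](CC)(CC)CC)C1
F8 | step 6 | C7 enol triflate, C5–OH, C6 unsubstituted | C=C(OS(=O)(=O)C(F)(F)F)[C@@H]1C[C@@H]2O[C@]2(C)[C@H](O)C1
F9 | step 6 | C7 enol triflate, C5 ketone, C6 unsubstituted | C=C(OS(=O)(=O)C(F)(F)F)[C@@H]1C[C@@H]2O[C@]2(C)C(=O)C1
F10 | step 6 | lithium C5–C6 enolate of F9 | [Li+].C=C(OS(=O)(=O)C(F)(F)F)[C@@H]1C[C@@H]2O[C@]2(C)C([O-])=C1
F11 | step 6 | C6 α'-hydroxy ketone (OH trans to the C1 substituent) | C=C(OS(=O)(=O)C(F)(F)F)[C@@H]1C[C@@H]2O[C@]2(C)C(=O)[C@H]1O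
F12 | step 1 | trimethylsilyl dienol ether of carvone | C=C(C)[C@@H]1CC=C(C)C(O[Si](C)(C)C)=C1
F13 | step 1 | trans-6-(trimethylsilyloxy)carvone | C=C(C)[C@@H]1CC=C(C)C(=O)[C@H]1O[Si](C)(C)C
F14 | step 1 | trans-6-hydroxycarvone | C=C(C)[C@@H]1CC=C(C)C(=O)[C@H]1O
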